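## Retrosynthetic overview

- The target is cut at the primary ester (formed second to last) into the side-chain acid 16 and the bicyclic diol lactone 31; its tertiary alcohol and CH2O carbon come from an exocyclic methylene, and that from a ring ketone.
- The cyclohexane ring of the core is closed last, by an aminocatalysed Michael/aldol-condensation annulation of isovaleraldehyde onto the seven-membered lactone 25.
- The enabling feature is the ring C5=C6 double bond of oxepinone 25, flanked by the lactone carbonyl C-7 and the exocyclic acetyl group on C-6 (an alkylidene β-keto lactone). C-5 is therefore a doubly activated acceptor, and the acetyl group supplies the last two ring carbons and the aldol donor.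
- Lactone 25 comes from a ring-closing metathesis and a selenoxide dehydrogenation.
- Acid 16 comes from (S)-cryptone, made from the same aldehyde with the same catalyst family. Ring order: side-chain cyclohexene (step 1), oxepinone (step 10), core cyclohexane (step 12).

Key step: step 12

Remark: β-keto lactones 22, 28 and 29 are drawn as keto tautomers, and the trans ring fusion is assumed to be the stable one. Bicyclic compounds carry 2-benzoxepine locants (C-1 lactone carbonyl, O-2, C-3, C-4, C-5, C-5a, C-6 isopropyl carbon, C-7, C-8, C-9, C-9a); monocyclic lactones carry oxepine locants.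

## Route

Step 1
Reactants: 1 3-methylbutanal; 2 but-3-en-2-one
Product: 5 (4S)-4-(propan-2-yl)cyclohex-2-en-1-one, via keto aldehyde 3 (not isolated), via ketol 4 (not isolated)
Conditions: (S)-α,α-diphenylprolinol methyl ether (5 mol %), ethyl 3,4-dihydroxybenzoate (20 mol %), neat, 4 °C; then LiOH (10 mol %), iPrOH, rt
Reagents that add atoms: none
Why: Enamine-mediated asymmetric Michael addition, in which the catalyst shields one enamine face and sets the isopropyl-bearing centre as S, is followed by a Robinson-type intramolecular aldol condensation that closes the cyclohexenone without touching that centre.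

Step 2
Reactants: 5 (4S)-4-(propan-2-yl)cyclohex-2-en-1-one
Product: 7 (3S,4S)-3-ethenyl-4-(propan-2-yl)cyclohex-1-en-1-yl trifluoromethanesulfonate, via magnesium enolate 6 (not isolated)
Conditions: CH2=CHMgBr, CuBr·SMe2 (10 mol %), THF, −78 °C; then N-(5-chloropyridin-2-yl)bis(trifluoromethanesulfonyl)imide, −78 → 0 °C
Reagents that add atoms: vinylmagnesium bromide, C=C[Mg]Br; N-(5-chloropyridin-2-yl)bis(trifluoromethanesulfonyl)imide, Clc1ccc(nc1)N(S(=O)(=O)C(F)(F)F)S(=O)(=O)C(F)(F)F
Why: Copper-catalysed conjugate addition of the Grignard reagent should occur anti to the neighbouring isopropyl group (trans product), and O-triflation of the regiodefined enolate fixes the ring double bond where the target needs it.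

Step 3
Reactants: 7 (3S,4S)-3-ethenyl-4-(propan-2-yl)cyclohex-1-en-1-yl trifluoromethanesulfonate
Product: 9 (3S,4S)-3-formyl-4-(propan-2-yl)cyclohex-1-en-1-yl trifluoromethanesulfonate, via diol 8 (not isolated)
Conditions: OsO4 (2 mol %), NaIO4 (3 equiv), 2,6-lutidine, 1,4-dioxane/H2O 3:1, rt
Reagents that add atoms: osmium tetroxide, O=[Os](=O)(=O)=O; sodium periodate, [Na+].[O-]I(=O)(=O)=O
Why: Lemieux–Johnson oxidation should attack the electron-richer monosubstituted vinyl group and leave the electron-poor enol triflate alkene alone; the lutidine buffer limits epimerisation of the new aldehyde, whose trans form is the stable one in any case.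

Step 4
Reactants: 9 (3S,4S)-3-formyl-4-(propan-2-yl)cyclohex-1-en-1-yl trifluoromethanesulfonate; 10 ethyl 2-(diethoxyphosphoryl)prop-2-enoate; 11 (4-methoxyphenyl)methanol
Product: 13 ethyl (2E)-2-{[(4-methoxyphenyl)methoxy]methyl}-3-[(1R,6S)-6-(propan-2-yl)-3-(trifluoromethanesulfonyloxy)cyclohex-2-en-1-yl]prop-2-enoate, via phosphonate carbanion 12 (not isolated)
Conditions: 11, NaH (1.0 equiv), THF, 0 °C; 10, −20 °C; then 9, −20 °C → rt
Reagents that add atoms: none
Why: Oxa-Michael addition of the alkoxide to the vinylphosphonate gives the α-substituted phosphonate carbanion, whose Horner–Wadsworth–Emmons reaction with the α-branched aldehyde should give mainly the (E)-enoate with the ring carbon trans to the ester.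

Step 5
Reactants: 13 ethyl (2E)-2-{[(4-methoxyphenyl)methoxy]methyl}-3-[(1R,6S)-6-(propan-2-yl)-3-(trifluoromethanesulfonyloxy)cyclohex-2-en-1-yl]prop-2-enoate
Product: 14 ethyl (2E)-3-[(1S,6S)-3-(hydroxymethyl)-6-(propan-2-yl)cyclohex-2-en-1-yl]-2-{[(4-methoxyphenyl)methoxy]methyl}prop-2-enoate
Conditions: Bu3SnCH2OH (1.5 equiv), Pd(PPh3)4 (5 mol %), LiCl (3 equiv), 1,4-dioxane, 90 °C
Reagents that add atoms: (tributylstannyl)methanol, OC[Sn](CCCC)(CCCC)CCCC
Why: Stille coupling of the alkenyl triflate with the hydroxymethyl stannane (chloride assists transmetalation) installs the CH2OH group without moving the double bond; the allylic ether is not ionised by zerovalent palladium.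

Step 6
Reactants: 14 ethyl (2E)-3-[(1S,6S)-3-(hydroxymethyl)-6-(propan-2-yl)cyclohex-2-en-1-yl]-2-{[(4-methoxyphenyl)methoxy]methyl}prop-2-enoate
Product: 15 ethyl (2E)-3-[(1S,6S)-3-({[tert-butyl(dimethyl)silyl]oxy}methyl)-6-(propan-2-yl)cyclohex-2-en-1-yl]-2-{[(4-methoxyphenyl)methoxy]methyl}prop-2-enoate
Conditions: TBSCl, imidazole, DMF, rt
Reagents that add atoms: tert-butyldimethylsilyl chloride, CC(C)(C)[Si](C)(C)Cl
Why: Standard silylation of the primary allylic alcohol, needed so that the acid cannot esterify itself in step 16.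

Step 7
Reactants: 15 ethyl (2E)-3-[(1S,6S)-3-({[tert-butyl(dimethyl)silyl]oxy}methyl)-6-(propan-2-yl)cyclohex-2-en-1-yl]-2-{[(4-methoxyphenyl)methoxy]methyl}prop-2-enoate
Product: 16 (2E)-3-[(1S,6S)-3-({[tert-butyl(dimethyl)silyl]oxy}methyl)-6-(propan-2-yl)cyclohex-2-en-1-yl]-2-{[(4-methoxyphenyl)methoxy]methyl}prop-2-enoic acid
Conditions: LiOH·H2O (3 equiv), THF/MeOH/H2O, rt → 40 °C; then dilute HCl to pH 4, 0 °C
Reagents that add atoms: lithium hydroxide, [Li+].[OH-]
Why: Saponification of the ethyl ester; the primary silyl ether and the benzylic ether should survive aqueous hydroxide and the brief mild acidification.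

Step 8
Reactants: 17 tert-butyl prop-2-enoate; 18 formaldehyde (37% aqueous)
Product: 19 tert-butyl 2-(hydroxymethyl)prop-2-enoate
Conditions: DABCO (0.3 equiv), 1,4-dioxane/H2O 1:1, rt
Reagents that add atoms: none
Why: Morita–Baylis–Hillman reaction of the acrylate with formaldehyde.

Step 9
Reactants: 19 tert-butyl 2-(hydroxymethyl)prop-2-enoate; 20 ethyl 2-acetylpent-4-enoate
Product: 21 tert-butyl 2-{[(2-acetylpent-4-enoyl)oxy]methyl}prop-2-enoate
Conditions: DMAP (20 mol %), toluene, reflux, 4 Å MS, BHT (trace)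
Reagents that add atoms: none
Why: DMAP-catalysed transesterification of the β-keto ester proceeds through the acylketene and is driven by removal of ethanol.

Step 10
Reactants: 21 tert-butyl 2-{[(2-acetylpent-4-enoyl)oxy]methyl}prop-2-enoate
Product: 22 tert-butyl 6-acetyl-7-oxo-2,5,6,7-tetrahydrooxepine-3-carboxylate (racemic)
Conditions: second-generation Hoveyda–Grubbs catalyst (5 mol %), toluene (0.005 M), 80 °C
Reagents that add atoms: none
Why: Ring-closing metathesis of the allyl group with the 1,1-disubstituted acrylate alkene closes the seven-membered lactone; the ring enforces the required geometry of the new trisubstituted alkene and dilution suppresses oligomers.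

Step 11
Reactants: 22 tert-butyl 6-acetyl-7-oxo-2,5,6,7-tetrahydrooxepine-3-carboxylate
Product: 25 tert-butyl 6-acetyl-7-oxo-2,7-dihydrooxepine-3-carboxylate, via selenide 23 (not isolated), via selenoxide 24 (not isolated)
Conditions: PhSeCl (1.1 equiv), pyridine, CH2Cl2, 0 °C; then 30% H2O2 (2 equiv), 0 °C → rt; product used directly
Reagents that add atoms: none
Why: α-Selenenylation of the β-keto lactone at the carbon between the two carbonyls and selenoxide syn-elimination, for which only the C-5 hydrogens are available, introduce the C5=C6 double bond.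

Step 12
Reactants: 25 tert-butyl 6-acetyl-7-oxo-2,7-dihydrooxepine-3-carboxylate; 1 3-methylbutanal
Product: 28 tert-butyl (5aS,6S,9aS)-1,9-dioxo-6-(propan-2-yl)-1,3,5a,6,9,9a-hexahydro-2-benzoxepine-4-carboxylate, via Michael adduct 26 (not isolated), via ketol 27 (not isolated)
Conditions: 1 (3 equiv), (S)-α,α-diphenylprolinol trimethylsilyl ether (20 mol %), PhCO2H (20 mol %), toluene, 0 °C → rt; evaporate excess 1; then p-TsOH·H2O (30 mol %), 4 Å MS, toluene, 40 °C
Reagents that add atoms: none
Why: The amine converts 1 into its (E)-enamine, which adds through its unshielded face to C-5 of 25, and hydrolysis gives keto aldehyde 26 (in equilibrium with its cyclic hemiacetal); acid then promotes aldol addition of the acetyl methyl group to the aldehyde and dehydration. The closest known reaction types are the diarylprolinol silyl ether catalysed Michael addition of aldehydes to nitroalkenes and alkylidene 1,3-dicarbonyl compounds, and the acid-mediated Robinson-type aldol condensation of keto aldehyde Michael adducts to cyclohexenones. The cyclohexane ring closes in a 6-(enolendo)-exo-trig aldol mode, the acetyl group supplying C-8 and C-9 and the aldehyde supplying C-7 and C-6. C-6 is set by the catalyst, whose diphenyl(silyloxy)methyl group blocks one enamine face; C-5a is set by the synclinal open transition state that gives the syn Michael adduct, the acetyl carbonyl (trans to the ring residue on the acceptor) pointing to the enamine nitrogen as the nitro group does in nitroalkene additions; C-9a is set by equilibration of the β-keto lactone to the trans ring fusion. The step needs attack at C-5 and not at C-4 of the dienyl lactone, which the double activation of C-5 secures, and carbocyclisation in preference to dehydration of the hemiacetal to a pyran, which mild acid and irreversible enone formation should favour.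

Step 13
Reactants: 28 tert-butyl (5aS,6S,9aS)-1,9-dioxo-6-(propan-2-yl)-1,3,5a,6,9,9a-hexahydro-2-benzoxepine-4-carboxylate
Product: 29 tert-butyl (5aS,6R,9aS)-1,9-dioxo-6-(propan-2-yl)-1,3,5a,6,7,8,9,9a-octahydro-2-benzoxepine-4-carboxylate
Conditions: H2 (1 atm), RhCl(PPh3)3 (5 mol %), benzene/EtOH 1:1, rt
Reagents that add atoms: none
Why: Homogeneous hydrogenation should reduce the cis-disubstituted enone alkene much faster than the trisubstituted ester-conjugated C4=C5 alkene and should not cleave the allylic lactone C–O bond.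

Step 14
Reactants: 29 tert-butyl (5aS,6R,9aS)-1,9-dioxo-6-(propan-2-yl)-1,3,5a,6,7,8,9,9a-octahydro-2-benzoxepine-4-carboxylate
Product: 30 tert-butyl (5aS,6R,9aS)-9-methylidene-1-oxo-6-(propan-2-yl)-1,3,5a,6,7,8,9,9a-octahydro-2-benzoxepine-4-carboxylate
Conditions: Zn, CH2Br2, TiCl4 (reagent pre-formed in THF, 5 °C, 3 d); then 29, CH2Cl2, 0 °C → rt
Reagents that add atoms: dibromomethane, BrCBr
Why: Takai–Lombardo methylenation uses a weakly basic titanium–zinc methylene reagent that methylenates enolisable ketones without epimerisation and leaves lactone and ester carbonyls alone.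

Step 15
Reactants: 30 tert-butyl (5aS,6R,9aS)-9-methylidene-1-oxo-6-(propan-2-yl)-1,3,5a,6,7,8,9,9a-octahydro-2-benzoxepine-4-carboxylate
Product: 31 tert-butyl (5aS,6R,9S,9aS)-9-hydroxy-9-(hydroxymethyl)-1-oxo-6-(propan-2-yl)-1,3,5a,6,7,8,9,9a-octahydro-2-benzoxepine-4-carboxylate
Conditions: OsO4 (2 mol %), NMO (1.3 equiv), acetone/H2O 8:1, 0 °C
Reagents that add atoms: osmium tetroxide, O=[Os](=O)(=O)=O; N-methylmorpholine N-oxide, C[N+]1([O-])CCOCC1
Why: Upjohn dihydroxylation selects the electron-rich 1,1-disubstituted alkene over the acrylate, and OsO4 should approach the exocyclic alkene from the equatorial direction, away from the axial hydrogens at C-5a and C-7, so that the new tertiary OH is equatorial (9S) and the CH2OH axial.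

Step 16
Reactants: 31 tert-butyl (5aS,6R,9S,9aS)-9-hydroxy-9-(hydroxymethyl)-1-oxo-6-(propan-2-yl)-1,3,5a,6,7,8,9,9a-octahydro-2-benzoxepine-4-carboxylate; 16 (2E)-3-[(1S,6S)-3-({[tert-butyl(dimethyl)silyl]oxy}methyl)-6-(propan-2-yl)cyclohex-2-en-1-yl]-2-{[(4-methoxyphenyl)methoxy]methyl}prop-2-enoic acid
Product: 33 fully protected ester (tert-butyl ester of the target with the side-chain ring CH2OH as TBS ether and the acrylate CH2OH as 4-methoxybenzyl ether), via mixed anhydride 32 (not isolated)
Conditions: 16 (1.2 equiv), 2,4,6-Cl3C6H2COCl, Et3N, THF, rt; then 31, DMAP, toluene, 0 °C → rt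
Reagents that add atoms: none
Why: Yamaguchi esterification acylates only the primary hydroxyl of the diol, because the tertiary hydroxyl is inert under these conditions.

Step 17
Reactants: 33 fully protected ester
Product: 34 target, (5aS,6R,9S,9aS)-9-hydroxy-9-({[(2E)-2-(hydroxymethyl)-3-[(1S,6S)-3-(hydroxymethyl)-6-(propan-2-yl)cyclohex-2-en-1-yl]prop-2-enoyl]oxy}methyl)-1-oxo-6-(propan-2-yl)-1,3,5a,6,7,8,9,9a-octahydro-2-benzoxepine-4-carboxylic acid
Conditions: TFA/CH2Cl2 1:2, anisole (10 equiv), H2O (5 equiv), 0 °C → rt; aqueous NaHCO3 wash, then pH 4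
Reagents that add atoms: none
Why: Acidolysis should remove the tert-butyl ester (as isobutene), the 4-methoxybenzyl ether (cation trapped by anisole) and the silyl ether in one operation, while the lactone, the ester link and the tertiary alcohol (flanked by two electron-withdrawing groups) should survive.

## Compound list

1 | 3-methylbutanal (isovaleraldehyde) | CC(C)CC=O | starting material
2 | but-3-en-2-one (methyl vinyl ketone) | CC(=O)C=C | starting material
3 | (2S)-5-oxo-2-(propan-2-yl)hexanal | CC(C)[C@@H](C=O)CCC(C)=O | intermediate (not isolated)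
4 | (4S)-3-hydroxy-4-(propan-2-yl)cyclohexan-1-one, C-3 epimers | CC(C)[C@@H]1CCC(=O)CC1O | intermediate (not isolated)
5 | (4S)-4-(propan-2-yl)cyclohex-2-en-1-one, (S)-cryptone | CC(C)[C@@H]1CCC(=O)C=C1 | intermediate
6 | bromomagnesium (3S,4S)-3-ethenyl-4-(propan-2-yl)cyclohex-1-en-1-olate | C=C[C@@H]1C=C(O[Mg]Br)CC[C@H]1C(C)C | intermediate (not isolated)
7 | (3S,4S)-3-ethenyl-4-(propan-2-yl)cyclohex-1-en-1-yl trifluoromethanesulfonate | C=C[C@@H]1C=C(OS(=O)(=O)C(F)(F)F)CC[C@H]1C(C)C | intermediate
8 | (3S,4S)-3-(1,2-dihydroxyethyl)-4-(propan-2-yl)cyclohex-1-en-1-yl trifluoromethanesulfonate, carbinol epimers | OCC(O)[C@@H]1C=C(OS(=O)(=O)C(F)(F)F)CC[C@H]1C(C)C | intermediate (not isolated)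
9 | (3S,4S)-3-formyl-4-(propan-2-yl)cyclohex-1-en-1-yl trifluoromethanesulfonate | O=C[C@@H]1C=C(OS(=O)(=O)C(F)(F)F)CC[C@H]1C(C)C | intermediate
10 | ethyl 2-(diethoxyphosphoryl)prop-2-enoate | CCOC(=O)C(=C)P(=O)(OCC)OCC | starting material
11 | (4-methoxyphenyl)methanol | COc1ccc(CO)cc1 | starting material
12 | ethyl 2-(diethoxyphosphoryl)-3-[(4-methoxyphenyl)methoxy]propanoate, formed as its sodium salt | CCOC(=O)C(COCc1ccc(OC)cc1)P(=O)(OCC)OCC | intermediate (not isolated)
13 | ethyl (2E)-2-{[(4-methoxyphenyl)methoxy]methyl}-3-[(1R,6S)-6-(propan-2-yl)-3-(trifluoromethanesulfonyloxy)cyclohex-2-en-1-yl]prop-2-enoate | CCOC(=O)/C(COCc1ccc(OC)cc1)=C/[C@@H]1C=C(OS(=O)(=O)C(F)(F)F)CC[C@H]1C(C)C | intermediate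
14 | ethyl (2E)-3-[(1S,6S)-3-(hydroxymethyl)-6-(propan-2-yl)cyclohex-2-en-1-yl]-2-{[(4-methoxyphenyl)methoxy]methyl}prop-2-enoate | CCOC(=O)/C(COCc1ccc(OC)cc1)=C/[C@@H]1C=C(CO)CC[C@H]1C(C)C | intermediate
15 | ethyl (2E)-3-[(1S,6S)-3-({[tert-butyl(dimethyl)silyl]oxy}methyl)-6-(propan-2-yl)cyclohex-2-en-1-yl]-2-{[(4-methoxyphenyl)methoxy]methyl}prop-2-enoate | CCOC(=O)/C(COCc1ccc(OC)cc1)=C/[C@@H]1C=C(CO[Si](C)(C)C(C)(C)C)CC[C@H]1C(C)C | intermediate
16 | (2E)-3-[(1S,6S)-3-({[tert-butyl(dimethyl)silyl]oxy}methyl)-6-(propan-2-yl)cyclohex-2-en-1-yl]-2-{[(4-methoxyphenyl)methoxy]methyl}prop-2-enoic acid | OC(=O)/C(COCc1ccc(OC)cc1)=C/[C@@H]1C=C(CO[Si](C)(C)C(C)(C)C)CC[C@H]1C(C)C | intermediate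
17 | tert-butyl prop-2-enoate | C=CC(=O)OC(C)(C)C | starting material
18 | formaldehyde | C=O | starting material
19 | tert-butyl 2-(hydroxymethyl)prop-2-enoate | C=C(CO)C(=O)OC(C)(C)C | intermediate
20 | ethyl 2-acetylpent-4-enoate | CCOC(=O)C(CC=C)C(C)=O | starting material
21 | tert-butyl 2-{[(2-acetylpent-4-enoyl)oxy]methyl}prop-2-enoate | C=CCC(C(C)=O)C(=O)OCC(=C)C(=O)OC(C)(C)C | intermediate
22 | tert-butyl 6-acetyl-7-oxo-2,5,6,7-tetrahydrooxepine-3-carboxylate (racemic) | CC(=O)C1CC=C(C(=O)OC(C)(C)C)COC1=O | intermediate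
23 | tert-butyl 6-acetyl-7-oxo-6-(phenylselanyl)-2,5,6,7-tetrahydrooxepine-3-carboxylate | CC(=O)C1([Se]c2ccccc2)CC=C(C(=O)OC(C)(C)C)COC1=O | intermediate (not isolated)
24 | tert-butyl 6-acetyl-6-(benzeneseleninyl)-7-oxo-2,5,6,7-tetrahydrooxepine-3-carboxylate | CC(=O)C1([Se](=O)c2ccccc2)CC=C(C(=O)OC(C)(C)C)COC1=O | intermediate (not isolated)
25 | tert-butyl 6-acetyl-7-oxo-2,7-dihydrooxepine-3-carboxylate | CC(=O)C1=CC=C(C(=O)OC(C)(C)C)COC1=O | intermediate
26 | tert-butyl (5R)-6-acetyl-5-[(2R)-3-methyl-1-oxobutan-2-yl]-7-oxo-2,5,6,7-tetrahydrooxepine-3-carboxylate, C-6 epimers and enol | CC(C)[C@@H](C=O)[C@H]1C=C(C(=O)OC(C)(C)C)COC(=O)C1C(C)=O | intermediate (not isolated)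
27 | tert-butyl (5aR,6R,9aS)-7-hydroxy-1,9-dioxo-6-(propan-2-yl)-1,3,5a,6,7,8,9,9a-octahydro-2-benzoxepine-4-carboxylate, C-7 epimers | CC(C)[C@H]1C(O)CC(=O)[C@H]2C(=O)OCC(C(=O)OC(C)(C)C)=C[C@H]12 | intermediate (not isolated)
28 | tert-butyl (5aS,6S,9aS)-1,9-dioxo-6-(propan-2-yl)-1,3,5a,6,9,9a-hexahydro-2-benzoxepine-4-carboxylate | CC(C)[C@H]1C=CC(=O)[C@H]2C(=O)OCC(C(=O)OC(C)(C)C)=C[C@H]12 | intermediate
29 | tert-butyl (5aS,6R,9aS)-1,9-dioxo-6-(propan-2-yl)-1,3,5a,6,7,8,9,9a-octahydro-2-benzoxepine-4-carboxylate | CC(C)[C@H]1CCC(=O)[C@H]2C(=O)OCC(C(=O)OC(C)(C)C)=C[C@H]12 | intermediate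
30 | tert-butyl (5aS,6R,9aS)-9-methylidene-1-oxo-6-(propan-2-yl)-1,3,5a,6,7,8,9,9a-octahydro-2-benzoxepine-4-carboxylate | CC(C)[C@H]1CCC(=C)[C@H]2C(=O)OCC(C(=O)OC(C)(C)C)=C[C@H]12 | intermediate
31 | tert-butyl (5aS,6R,9S,9aS)-9-hydroxy-9-(hydroxymethyl)-1-oxo-6-(propan-2-yl)-1,3,5a,6,7,8,9,9a-octahydro-2-benzoxepine-4-carboxylate | CC(C)[C@H]1CC[C@@](O)(CO)[C@H]2C(=O)OCC(C(=O)OC(C)(C)C)=C[C@H]12 | intermediate
32 | mixed anhydride of acid 16 with 2,4,6-trichlorobenzoic acid | O=C(OC(=O)c1c(Cl)cc(Cl)cc1Cl)/C(COCc1ccc(OC)cc1)=C/[C@@H]1C=C(CO[Si](C)(C)C(C)(C)C)CC[C@H]1C(C)C | intermediate (not isolated)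
33 | fully protected ester: tert-butyl ester of 34 with side-chain ring CH2OH as TBS ether and acrylate CH2OH as 4-methoxybenzyl ether | CC(C)[C@H]1CC[C@@](O)(COC(=O)/C(COCc3ccc(OC)cc3)=C/[C@@H]3C=C(CO[Si](C)(C)C(C)(C)C)CC[C@H]3C(C)C)[C@H]2C(=O)OCC(C(=O)OC(C)(C)C)=C[C@H]12 | intermediate
34 | (5aS,6R,9S,9aS)-9-hydroxy-9-({[(2E)-2-(hydroxymethyl)-3-[(1S,6S)-3-(hydroxymethyl)-6-(propan-2-yl)cyclohex-2-en-1-yl]prop-2-enoyl]oxy}methyl)-1-oxo-6-(propan-2-yl)-1,3,5a,6,7,8,9,9a-octahydro-2-benzoxepine-4-carboxylic acid | CC(C)[C@H]1CC[C@@](O)(COC(=O)/C(=C/[C@@H]2C=C(CO)CC[C@H]2C(C)C)CO)[C@H]2C(=O)OCC(C(=O)O)=C[C@H]12 | target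

## Step count and risks

Total steps: 17. Longest linear sequence: 10 (steps 8 to 17, from tert-butyl acrylate); the side-chain branch (steps 1 to 7) joins at step 16.

Steps most likely to fail:

1. Step 12. The enamine may add to the wrong face of the lactone alkene (poor control at C-5a), and the acid stage may dehydrate the intermediate hemiacetal to a pyran, or epimerise C-6, instead of closing the carbocycle. The fallback sets out from 25 and changes the bond-forming mode to Lewis acid catalysis. A Cu(OTf)2/tert-butyl-bis(oxazoline)-catalysed inverse-electron-demand hetero-Diels–Alder reaction of the acetyl/C5=C6 oxadiene unit with (E)-1-ethoxy-3-methylbut-1-ene (CH2Cl2, −40 °C; ligand enantiomer chosen for the 5aS series) should give the bicyclic 2-ethoxydihydropyran F1. Endo approach of the (E)-enol ether places the isopropyl group trans to the lactone ring residue. Mild hydrolysis of the mixed acetal (PPTS, wet acetone) releases keto aldehyde 26, which is closed with piperidinium acetate or p-TsOH, and the route is rejoined at 28.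

2. Step 14. Enolisation and chelation of the β-keto lactone may consume the methylene reagent, and residual Lewis acid may attack the tert-butyl ester. The fallback sets out from 29 and replaces carbonyl methylenation by addition and elimination. CeCl3-promoted addition of Me3SiCH2MgCl (THF, −78 °C), which suppresses enolisation of readily enolised carbonyl compounds, should give the β-hydroxysilane F2. Peterson elimination under acidic conditions (aqueous HF, MeCN) then gives the exocyclic alkene, and the route is rejoined at 30.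

3. Step 10. Closure of the seven-membered lactone by metathesis may be slow compared with oligomerisation, and the β-keto ester may chelate and deactivate the catalyst. The fallback sets out from 17 and closes the ring by condensation instead, bypassing 21 and 22. A Morita–Baylis–Hillman reaction of 17 with 2,2-dimethoxyacetaldehyde (DABCO) gives tert-butyl 3-hydroxy-4,4-dimethoxy-2-methylidenebutanoate F3. NBS/Me2S converts it with allylic transposition into the (Z)-allylic bromide F4. Displacement with lithium acetoacetate (DMF) gives the acetoacetate F5. Acetal hydrolysis (LiBF4, wet MeCN) gives the aldehyde F6, and an intramolecular Knoevenagel condensation (piperidinium acetate, CH2Cl2, high dilution, 4 Å MS) closes the oxepinone, so the route is rejoined at 25.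

Further compounds
F1 | step 12 | bicyclic 2-ethoxy-3,4-dihydro-2H-pyran from 25 and (E)-1-ethoxy-3-methylbut-1-ene, isopropyl trans to the lactone ring residue, acetal carbon unassigned | CCOC1OC(C)=C2C(=O)OCC(C(=O)OC(C)(C)C)=C[C@@H]2[C@H]1C(C)C
F2 | step 14 | tert-butyl (5aS,6R,9aS)-9-hydroxy-1-oxo-6-(propan-2-yl)-9-[(trimethylsilyl)methyl]-1,3,5a,6,7,8,9,9a-octahydro-2-benzoxepine-4-carboxylate, C-9 epimers | CC(C)[C@H]1CCC(O)(C[Si](C)(C)C)[C@H]2C(=O)OCC(C(=O)OC(C)(C)C)=C[C@H]12
F3 | step 10 | tert-butyl 3-hydroxy-4,4-dimethoxy-2-methylidenebutanoate | CC(C)(C)OC(=O)C(=C)C(O)C(OC)OC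
F4 | step 10 | tert-butyl (2Z)-2-(bromomethyl)-4,4-dimethoxybut-2-enoate | CC(C)(C)OC(=O)/C(CBr)=C/C(OC)OC
F5 | step 10 | tert-butyl (2E)-4,4-dimethoxy-2-{[(3-oxobutanoyl)oxy]methyl}but-2-enoate | CC(=O)CC(=O)OC/C(C(=O)OC(C)(C)C)=C\C(OC)OC
F6 | step 10 | tert-butyl (2E)-4-oxo-2-{[(3-oxobutanoyl)oxy]methyl}but-2-enoate | CC(=O)CC(=O)OC/C(C(=O)OC(C)(C)C)=C\C=O
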